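The autumn run is the slower one: after 25.0 min it keeps 47% of its substrate free, more than the 26% of the noon run. I must decide whether the new flask stays until 40 min or stops while substrate still holds most.

| setting | autumn | noon | flask |
|---|---|---|---|
| substrate | 12 mM | 27 mM | 18 mM |
| remark | run made earlier | run made earlier |  |
| time |  |  | 40 min |

| run | time / min | target / % | substrate / % | side product / % |
|---|---|---|---|---|
| autumn | 2.00 | 6 | 92 | 3 |
| autumn | 4.00 | 8 | 86 | 1 |
| autumn | 6.00 | 14 | 78 | 3 |
| autumn | 12.0 | 20 | 65 | 12 |
| autumn | 25.0 | 19 | 47 | 30 |
| noon | 2.00 | 12 | 81 | 4 |
| noon | 6.00 | 21 | 63 | 11 |
| noon | 12.0 | 26 | 45 | 26 |
| noon | 15.0 | 24 | 36 | 32 |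
| noon | 25.0 | 22 | 26 | 50 |

(readings scatter by 1.5 percentage points)

- percent here means substrate units held: one target counts as two
- percent here means substrate units held: one side product counts as three
- the analysis behind the earlier runs scatters by 1.5 percentage points, standard deviation
- a reading or a percentage of target counts all its forms, free or not
- a reading or a percentage of substrate is of its free form alone

- the species in which most of what was charged as substrate, at 40 min sits (substrate / target / side product)
- the largest share itself, whichever of these holds it, in percent of the substrate charged

I test a guess: equal charged [substrate] times time gives equal percentages. I count that product against its value at the noon run's last reading, so that reading stands at one. This reach, a reduced time, is 1.07 for the flask. The autumn run at 25.0 min has 0.444, and the noon run at 12.0 min has 0.480. Their substrate differs by 2 percentage points and their side product by 4 points, against a scatter of 1.5 points. Their target does not match, at 19% and 26%, so I use the reach for substrate and side product.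

The flask therefore lies a little past the noon run's end, where side product stands at 50% and substrate at 26%. Carrying on the noon run's last slope, I reckon 53.0% side product. I leave the flask until 40 min if I want side product.

The forecast says side product at 52%, a little below my figure. It reads from the same run: “the noon run had 22% target and 50% side product”.

The flask gives side product at 55.9%, with substrate at 23.8% and target at 18.5%.

    2 substrate → target (k = 0.0250 M⁻¹ s⁻¹)
    substrate + target ⇌ idle adduct, settled at all times (K = 50.0 M⁻¹)
    substrate + target → side product (k = 0.140 M⁻¹ s⁻¹)
    2 substrate → homo dimer (k = 2.10 × 10⁻⁵ M⁻¹ s⁻¹)

The forecast held. The idle adduct holds 4.91% at 40.0 min, less than the 32 points by which side product leads substrate. At reach 1.07 the flask stands past the noon run's end, and side product leads in both. Stopped at 15 min, the same flask has reach 0.400, below the autumn run's 0.444, where substrate led side product by 47% to 30%. So I reckon substrate on top there. That stopped flask holds substrate on top, at 48%, with side product at 24.2%.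

(Readings and results are simulated on assumed constants; noise was put on by code.)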